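**Strategy.** The route rests on cutting ring A (C1–C2–C3–C4–C5–C10) at C4–C5 and C1–C10. The key step exploits the fact that every stereocentre of the target lies on this ring, oxygen on C1 and C3, methyl on C4 and on quaternary C5: a catalytic enantioselective Diels–Alder reaction of a (1E,3Z)-1,3-bis(silyloxy)penta-1,3-diene (C1–C4) with a formyl-activated trisubstituted alkene (C10=C5, methyl on C5) closes ring A and sets C1, C4, C5 and C10 in one operation, leaving a formyl carbon (C9) and an ester carbon (C6) as anchors. Ring B follows by inserting C7–C8 between these anchors; acetone supplies C11–C13, and a last singlet-oxygen ene reaction creates the C11 hydroperoxide and C6=C7.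

Key step: step 6

Remark on numbering: target locants are used for all intermediates (ring A = C1, C2, C3, C4, C5, C10; ring B = C5 to C10; C11–C13 on C7); "syn" means on the face of the C5 methyl group, "anti" the other face.

Assumption: the sense of induction in step 6 is taken to follow the usual formyl C–H···O binding model of protonated oxazaborolidines; the (S)-prolinol-derived catalyst is written, and its mirror image is used instead if that model assigns the required Re-face attack at C10 to it.

Step 1
Reactants: 1 ethyl vinyl ether; 2 propanoyl chloride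
Product: 4 (E)-1-ethoxypent-1-en-3-one, via chloro ether adduct 3 (not isolated)
Conditions: 1 (3 equiv), neat, 0 °C to rt; then Et3N, Et2O, 0 °C to rt; distil
Reagents that add atoms: none
Why: Acylation of an enol ether by an acid chloride followed by amine-induced loss of HCl gives the β-alkoxy enone, whose (E)-isomer is the stable one.

Step 2
Reactants: 4 (E)-1-ethoxypent-1-en-3-one
Product: 6 (E)-1-(tert-butyldimethylsilyloxy)pent-1-en-3-one, via sodium enolate 5 (not isolated)
Conditions: NaOH (1.0 equiv), MeOH/H2O, 0 °C to rt; evaporate and dry; t-BuMe2SiCl, THF, 0 °C to rt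
Reagents that add atoms: sodium hydroxide, [Na+].[OH-]; tert-butyldimethylsilyl chloride, CC(C)(C)[Si](C)(C)Cl
Why: Addition–elimination of hydroxide on the vinylogous ester gives the sodium salt of the β-keto aldehyde, and O-silylation of such salts is known to give the (E)-β-silyloxy enone.

Step 3
Reactants: 6 (E)-1-(tert-butyldimethylsilyloxy)pent-1-en-3-one
Product: 7 (1E,3Z)-1,3-bis(tert-butyldimethylsilyloxy)penta-1,3-diene
Conditions: t-BuMe2SiOTf, Et3N, Et2O, 0 °C
Reagents that add atoms: tert-butyldimethylsilyl trifluoromethanesulfonate, CC(C)(C)[Si](C)(C)OS(=O)(=O)C(F)(F)F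
Why: Soft enolisation of the ethyl ketone (silyl triflate and amine) gives the silyl enol ether with methyl cis to oxygen, the (Z)-isomer favoured by allylic strain, so both terminal substituents of the s-cis diene point outwards.

Step 4
Reactants: 8 2,2-dimethoxyacetaldehyde; 9 methyl 2-(triphenylphosphoranylidene)propanoate
Product: 10 methyl (E)-4,4-dimethoxy-2-methylbut-2-enoate
Conditions: CH2Cl2, rt
Reagents that add atoms: none
Why: Wittig olefination with a stabilised ylide gives the trisubstituted enoate with the ester trans to the acetal carbon, the (E)-isomer.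

Step 5
Reactants: 10 methyl (E)-4,4-dimethoxy-2-methylbut-2-enoate
Product: 11 methyl (E)-2-methyl-4-oxobut-2-enoate
Conditions: Amberlyst-15 (H+ resin), acetone/H2O, rt; used fresh
Reagents that add atoms: water, O
Why: Acid-catalysed acetal hydrolysis frees the aldehyde without touching the (E)-alkene, which is the thermodynamically preferred isomer.

Step 6
Reactants: 7 (1E,3Z)-1,3-bis(tert-butyldimethylsilyloxy)penta-1,3-diene; 11 methyl (E)-2-methyl-4-oxobut-2-enoate
Product: 12 methyl (1R,2R,5R,6S)-3,5-bis(tert-butyldimethylsilyloxy)-6-formyl-1,2-dimethylcyclohex-3-ene-1-carboxylate (ring A adduct: C1 OTBS; C2=C3 silyl enol ether; C4 Me; C5 Me and CO2Me = C6; C10 CHO = C9)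
Conditions: 7 (1.5 equiv), (S)-diphenylprolinol-derived B-(o-tolyl)oxazaborolidine (C24H24BNO, 20 mol %), HN(SO2CF3)2 (18 mol %), CH2Cl2, −78 °C; Et3N quench; Et3N-washed silica
Reagents that add atoms: none
Why: The protonated oxazaborolidine binds the formyl oxygen of 11 and the electron-rich diene 7 adds in a concerted but asynchronous [4+2] cycloaddition in which C4, the nucleophilic terminus beside the silyloxy carbon C3, bonds first to C5 (β to the formyl group) and C1 then closes onto C10. The closest known reaction type is the chiral oxazaborolidinium-catalysed Diels–Alder reaction of enals with silyloxy dienes, together with additions of 1-oxy-3-silyloxy dienes to doubly activated trisubstituted alkenes. Ring A, the only ring formed, is closed by [4+2] cycloaddition through the bonds C4–C5 and C1–C10. C1 and C4 come out cis because both terminal substituents of the (1E,3Z)-diene point outwards, the C5 methyl and the C10 formyl are cis (ester anti) because the alkene is (E), the endo position of the bound formyl group puts the C5 methyl on the face of the C1 oxygen and the C4 methyl, and the absolute sense (diene on the Re face at C10) comes from the catalyst. The step needs regio-, endo- and facial selectivity: the first two follow from the formyl group being the only carbonyl that is complexed, the third from the chiral pocket. Silyl groups of the tert-butyldimethyl type on both oxygens keep diene and adduct intact under the acidic catalyst and suppress achiral silyl-cation catalysis.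

Step 7
Reactants: 12 ring A adduct; 13 ethyltriphenylphosphonium bromide
Product: 14 ring A (Z)-propenyl ester (as 12 with C10 carrying (Z)-CH=CH–CH3 = C9=C8–C7)
Conditions: 13 (1.5 equiv), KN(SiMe3)2, THF, 0 °C; then 12, −78 to 0 °C
Reagents that add atoms: none
Why: Wittig olefination with a small, salt-free non-stabilised ylide adds to the hindered aldehyde faster than it deprotonates C10, giving the (Z)-alkene, whose geometry is of no later consequence.

Step 8
Reactants: 14 ring A (Z)-propenyl ester
Product: 15 C3 ketone (C1 OTBS retained)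
Conditions: Bu4NF (1.05 equiv), AcOH (1.2 equiv), THF, −78 to −20 °C
Reagents that add atoms: none
Why: Buffered fluoride desilylation cleaves the silyl enol ether far faster than the alkyl silyl ether, and the acetic acid protonates the enolate at C2 before the C1 silyloxy group can be eliminated.

Step 9
Reactants: 15 C3 ketone
Product: 16 C3 alcohol (hydroxyl syn)
Conditions: LiBH(s-Bu)3 (L-Selectride, 1.2 equiv), THF, −78 °C; AcOH quench at −78 °C
Reagents that add atoms: none
Why: Bulky-hydride ketone reduction, in which hydride attacks C3 from the face anti to the neighbouring C4 methyl, the C1 silyloxy group and the C5 methyl (equatorial attack, as in the reduction of 2-methylcyclohexanone to the cis alcohol), so the new hydroxyl is syn; the cold quench avoids silyl migration from O1 and the hindered ester is not reduced.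

Step 10
Reactants: 16 C3 alcohol
Product: 17 C3 triethylsilyl ether
Conditions: Et3SiOTf, 2,6-lutidine, CH2Cl2, −78 to 0 °C
Reagents that add atoms: triethylsilyl trifluoromethanesulfonate, CC[Si](CC)(CC)OS(=O)(=O)C(F)(F)F
Why: Silyl triflate silylation protects the hindered secondary alcohol with a group that can later be removed in the presence of the C1 tert-butyldimethylsilyl ether.

Step 11
Reactants: 17 C3 triethylsilyl ether
Product: 19 C8 alcohol (2-hydroxypropyl on C10; C8 epimers), via B-alkyl-9-BBN adduct 18 (not isolated)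
Conditions: 9-BBN (9-borabicyclo[3.3.1]nonane, 2 equiv), THF, rt to 60 °C; then H2O2, aq NaOH, 0 °C
Reagents that add atoms: hydrogen peroxide, OO
Why: Hydroboration–oxidation, in which the bulky borane places boron on C8, the alkene carbon remote from the branched ring carbon C10, so that oxygen ends on C8; the C8 configuration is erased in step 13.

Step 12
Reactants: 19 C8 alcohol
Product: 20 diol (hydroxymethyl C6 on C5; C8 alcohol)
Conditions: LiAlH4, THF, 0 °C to rt
Reagents that add atoms: none
Why: Hydride reduction of the neopentyl ester (or of any δ-lactone formed from it with the C8 hydroxyl) gives the primary alcohol, the silyl ethers being inert.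

Step 13
Reactants: 20 diol
Product: 21 keto aldehyde (C6 formyl on C5; 2-oxopropyl C9–C8(=O)–C7 on C10)
Conditions: Dess–Martin periodinane (2.5 equiv), NaHCO3, CH2Cl2, 0 °C to rt
Reagents that add atoms: none
Why: Buffered Dess–Martin oxidation converts both alcohols at once, and the aldehyde on quaternary C5 cannot enolise or epimerise.

Step 14
Reactants: 21 keto aldehyde
Product: 23 trans-fused eremophil-6-en-8-one (1-OTBS; 3-OTES; 10-H anti), via aldol 22 (not isolated)
Conditions: KOH, MeOH, 0 °C to rt
Reagents that add atoms: none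
Why: Intramolecular aldol condensation of the methyl ketone carbon C7 onto the non-enolisable C6 aldehyde closes ring B as a six-membered enone, the alternative attack through C9 leading only reversibly to a four-membered ring.

Step 15
Reactants: 23 trans-fused eremophil-6-en-8-one; 24 acetone
Product: 26 11-hydroxyeremophilan-8-one (C7 carries C(OH)Me2; C7 epimers), via lithium enolate 25 (not isolated)
Conditions: LiBH(s-Bu)3 (1.1 equiv), THF, −78 °C; ZnCl2; then 24 (excess), −78 to −40 °C; aq NH4Cl
Reagents that add atoms: none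
Why: Conjugate reduction of the β-unsubstituted enone by the bulky borohydride (as with steroidal 1-en-3-ones) gives the C7 enolate regiospecifically, and its aldol addition to acetone attaches C11–C13 at C7.

Step 16
Reactants: 26 11-hydroxyeremophilan-8-one
Product: 28 eremophil-7(11)-en-8-one (1-OTBS; 3-OTES), via mesylate 27 (not isolated)
Conditions: MeSO2Cl, Et3N, CH2Cl2, 0 °C to rt; then DBU, rt
Reagents that add atoms: none
Why: Mesylation of the tertiary aldol hydroxyl and E1cB elimination through the acidic C7–H give the conjugated, tetrasubstituted isopropylidene ketone.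

Step 17
Reactants: 28 eremophil-7(11)-en-8-one
Product: 30 eremophila-7(11),9-dien-8-one (1-OTBS; 3-OTES), via trimethylsilyl dienol ether 29 (not isolated)
Conditions: LiN(i-Pr)2, THF, −78 °C; Me3SiCl; then Pd(OAc)2 (1.1 equiv), MeCN, rt
Reagents that add atoms: none
Why: Saegusa–Ito oxidation, in which kinetic deprotonation can occur only at C9 (the sole sp3 α-carbon), and palladium-mediated dehydrosilylation with loss of the C10 hydrogen gives the C9=C10 enone, removing the C10 stereocentre.

Step 18
Reactants: 30 eremophila-7(11),9-dien-8-one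
Product: 31 3-hydroxy-1-(tert-butyldimethylsilyloxy)eremophila-7(11),9-dien-8-one
Conditions: pyridinium p-toluenesulfonate (cat.), MeOH/CH2Cl2, 0 °C
Reagents that add atoms: none
Why: Acid-catalysed methanolysis (selective desilylation) cleaves the triethylsilyl ether much faster than the secondary tert-butyldimethylsilyl ether.

Step 19
Reactants: 31 3-hydroxy dienone; 32 angelic acid
Product: 34 3-angeloyloxy-1-(tert-butyldimethylsilyloxy)eremophila-7(11),9-dien-8-one, via mixed anhydride 33 (not isolated)
Conditions: 32, 2,4,6-trichlorobenzoyl chloride, Et3N, toluene, rt; then 31, toluene, 80 °C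
Reagents that add atoms: none
Why: Yamaguchi-type esterification through the mixed anhydride without a nucleophilic catalyst, a protocol known to keep the (Z)-geometry of angelates; the alcohol attacks the less hindered angeloyl carbonyl.

Step 20
Reactants: 34 3-angeloyloxy-1-silyloxy dienone
Product: 35 3-angeloyloxy-1-hydroxyeremophila-7(11),9-dien-8-one
Conditions: HF·pyridine, pyridine, THF, 0 °C to rt
Reagents that add atoms: none
Why: Fluoride desilylation under buffered, weakly acidic conditions frees the C1 hydroxyl without affecting the angelate or the dienone.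

Step 21
Reactants: 35 3-angeloyloxy-1-hydroxyeremophila-7(11),9-dien-8-one
Product: 36 (1R,3S,4R,5R)-1-hydroxy-11-hydroperoxy-8-oxoeremophila-6,9-dien-3-yl (Z)-2-methylbut-2-enoate (CNP0300636.1)
Conditions: O2, tetraphenylporphyrin (cat.), visible light, CH2Cl2, 0 °C
Reagents that add atoms: dioxygen, O=O
Why: Schenck ene reaction of singlet oxygen with the s-cis enone, in which oxygen adds to the β-carbon C11 and hydrogen is taken from C6, the group geminal to the carbonyl on C7, giving the tertiary hydroperoxide and C6=C7 without a new stereocentre; the tetrasubstituted C7=C11 bond should react faster than the angelate or the C9=C10 enone.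

**Compound list**

1 | ethyl vinyl ether | C=COCC | starting material
2 | propanoyl chloride | CCC(Cl)=O | starting material
3 | 1-chloro-1-ethoxypentan-3-one | CCOC(Cl)CC(=O)CC | intermediate
4 | (E)-1-ethoxypent-1-en-3-one | CCO/C=C/C(=O)CC | intermediate
5 | sodium (E)-3-oxopent-1-en-1-olate | CCC(=O)/C=C/[O-].[Na+] | intermediate
6 | (E)-1-(tert-butyldimethylsilyloxy)pent-1-en-3-one | CCC(=O)/C=C/O[Si](C)(C)C(C)(C)C | intermediate
7 | (1E,3Z)-1,3-bis(tert-butyldimethylsilyloxy)penta-1,3-diene | C/C=C(\O[Si](C)(C)C(C)(C)C)/C=C/O[Si](C)(C)C(C)(C)C | intermediate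
8 | 2,2-dimethoxyacetaldehyde | COC(OC)C=O | starting material
9 | methyl 2-(triphenylphosphoranylidene)propanoate | COC(=O)C(C)=P(c1ccccc1)(c1ccccc1)c1ccccc1 | starting material
10 | methyl (E)-4,4-dimethoxy-2-methylbut-2-enoate | COC(OC)/C=C(\C)C(=O)OC | intermediate
11 | methyl (E)-2-methyl-4-oxobut-2-enoate | O=C/C=C(\C)C(=O)OC | intermediate
12 | methyl (1R,2R,5R,6S)-3,5-bis(tert-butyldimethylsilyloxy)-6-formyl-1,2-dimethylcyclohex-3-ene-1-carboxylate (C1 OTBS, C4 Me, C5 Me and C10 CHO syn; CO2Me anti) | C[C@H]1C(O[Si](C)(C)C(C)(C)C)=C[C@@H](O[Si](C)(C)C(C)(C)C)[C@@H](C=O)[C@]1(C)C(=O)OC | intermediate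
13 | ethyltriphenylphosphonium bromide | CC[P+](c1ccccc1)(c1ccccc1)c1ccccc1.[Br-] | starting material
14 | ring A (Z)-propenyl ester (12 with (Z)-prop-1-enyl on C10, same configuration) | C[C@H]1C(O[Si](C)(C)C(C)(C)C)=C[C@@H](O[Si](C)(C)C(C)(C)C)[C@@H](/C=C\C)[C@]1(C)C(=O)OC | intermediate
15 | C3 ketone (C1 OTBS, C4 Me, C5 Me and C10 propenyl syn; CO2Me anti) | C[C@H]1C(=O)C[C@@H](O[Si](C)(C)C(C)(C)C)[C@@H](/C=C\C)[C@]1(C)C(=O)OC | intermediate
16 | C3 alcohol (C3 OH syn) | C[C@H]1[C@@H](O)C[C@@H](O[Si](C)(C)C(C)(C)C)[C@@H](/C=C\C)[C@]1(C)C(=O)OC | intermediate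
17 | C3 triethylsilyl ether of 16 | C[C@H]1[C@@H](O[Si](CC)(CC)CC)C[C@@H](O[Si](C)(C)C(C)(C)C)[C@@H](/C=C\C)[C@]1(C)C(=O)OC | intermediate
18 | B-alkyl-9-BBN adduct of 17 (boron on C8) | C[C@H]1[C@@H](O[Si](CC)(CC)CC)C[C@@H](O[Si](C)(C)C(C)(C)C)[C@@H](CC(C)B2C3CCCC2CCC3)[C@]1(C)C(=O)OC | intermediate
19 | C8 alcohol (2-hydroxypropyl on C10, C8 epimers) | C[C@H]1[C@@H](O[Si](CC)(CC)CC)C[C@@H](O[Si](C)(C)C(C)(C)C)[C@@H](CC(C)O)[C@]1(C)C(=O)OC | intermediate
20 | diol (hydroxymethyl on C5, 2-hydroxypropyl on C10) | C[C@H]1[C@@H](O[Si](CC)(CC)CC)C[C@@H](O[Si](C)(C)C(C)(C)C)[C@@H](CC(C)O)[C@]1(C)CO | intermediate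
21 | keto aldehyde (formyl on C5, 2-oxopropyl on C10) | C[C@H]1[C@@H](O[Si](CC)(CC)CC)C[C@@H](O[Si](C)(C)C(C)(C)C)[C@@H](CC(C)=O)[C@]1(C)C=O | intermediate
22 | aldol (trans-fused 6-hydroxyeremophilan-8-one, C6 epimers) | C[C@H]1[C@@H](O[Si](CC)(CC)CC)C[C@@H](O[Si](C)(C)C(C)(C)C)[C@H]2CC(=O)CC(O)[C@]12C | intermediate
23 | trans-fused eremophil-6-en-8-one (1-OTBS and 3-OTES syn, 10-H anti) | C[C@H]1[C@@H](O[Si](CC)(CC)CC)C[C@@H](O[Si](C)(C)C(C)(C)C)[C@H]2CC(=O)C=C[C@]12C | intermediate
24 | acetone | CC(C)=O | starting material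
25 | lithium enolate (C7=C8–OLi) of the saturated ketone | C[C@H]1[C@@H](O[Si](CC)(CC)CC)C[C@@H](O[Si](C)(C)C(C)(C)C)[C@H]2CC([O-])=CC[C@]12C.[Li+] | intermediate
26 | 11-hydroxyeremophilan-8-one (1-OTBS, 3-OTES, C7 epimers) | C[C@H]1[C@@H](O[Si](CC)(CC)CC)C[C@@H](O[Si](C)(C)C(C)(C)C)[C@H]2CC(=O)C(C(C)(C)O)C[C@]12C | intermediate
27 | C11 mesylate of 26 | C[C@H]1[C@@H](O[Si](CC)(CC)CC)C[C@@H](O[Si](C)(C)C(C)(C)C)[C@H]2CC(=O)C(C(C)(C)OS(C)(=O)=O)C[C@]12C | intermediate
28 | eremophil-7(11)-en-8-one (1-OTBS, 3-OTES, 10-H anti) | C[C@H]1[C@@H](O[Si](CC)(CC)CC)C[C@@H](O[Si](C)(C)C(C)(C)C)[C@H]2CC(=O)C(=C(C)C)C[C@]12C | intermediate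
29 | trimethylsilyl dienol ether (C8 OSiMe3, C8=C9, C7=C11) | C[C@H]1[C@@H](O[Si](CC)(CC)CC)C[C@@H](O[Si](C)(C)C(C)(C)C)[C@H]2C=C(O[Si](C)(C)C)C(=C(C)C)C[C@]12C | intermediate
30 | eremophila-7(11),9-dien-8-one (1-OTBS, 3-OTES, both syn) | C[C@H]1[C@@H](O[Si](CC)(CC)CC)C[C@@H](O[Si](C)(C)C(C)(C)C)C2=CC(=O)C(=C(C)C)C[C@]12C | intermediate
31 | 3-hydroxy-1-(tert-butyldimethylsilyloxy)eremophila-7(11),9-dien-8-one | C[C@H]1[C@@H](O)C[C@@H](O[Si](C)(C)C(C)(C)C)C2=CC(=O)C(=C(C)C)C[C@]12C | intermediate
32 | angelic acid, (Z)-2-methylbut-2-enoic acid | C/C=C(/C)C(=O)O | starting material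
33 | angelic 2,4,6-trichlorobenzoic anhydride | C/C=C(/C)C(=O)OC(=O)c1c(Cl)cc(Cl)cc1Cl | intermediate
34 | 3-angeloyloxy-1-(tert-butyldimethylsilyloxy)eremophila-7(11),9-dien-8-one | C[C@H]1[C@@H](OC(=O)/C(C)=C\C)C[C@@H](O[Si](C)(C)C(C)(C)C)C2=CC(=O)C(=C(C)C)C[C@]12C | intermediate
35 | 3-angeloyloxy-1-hydroxyeremophila-7(11),9-dien-8-one | C[C@H]1[C@@H](OC(=O)/C(C)=C\C)C[C@@H](O)C2=CC(=O)C(=C(C)C)C[C@]12C | intermediate
36 | (1R,3S,4R,5R)-1-hydroxy-11-hydroperoxy-8-oxoeremophila-6,9-dien-3-yl (Z)-2-methylbut-2-enoate | C[C@H]1[C@@H](OC(=O)/C(C)=C\C)C[C@@H](O)C2=CC(=O)C(C(C)(C)OO)=C[C@]12C | target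

**Step count.** Total: 21 steps. Longest linear sequence: 19 steps (steps 1–3 and 6–21).

**Steps most likely to fail**

1. Step 6. The cycloaddition may not turn over, or may give poor facial selectivity. The C4–C5 bond forms between a methyl-bearing diene terminus and a fully substituted alkene carbon, and the acidic catalyst may desilylate the diene. Fallback: from 7 and 11 the cycloaddition is run without chiral control (Me2AlCl, CH2Cl2, −78 °C), which should give the same endo adduct as a racemate, that is 12 together with its mirror image F1. The enantiomers are separated by preparative HPLC on a chiral stationary phase (amylose tris(3,5-dimethylphenylcarbamate), hexane/i-PrOH), and 12 re-enters the route at step 7.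

2. Step 15. Direct 1,2-reduction of the carbonyl may compete with hydride delivery to the neopentyl β-carbon C6, and the enolate may be quenched by proton transfer from acetone instead of adding to it. Fallback: from 23, 1,4-hydrosilylation (Et3SiH, RhCl(PPh3)3 cat., benzene, 60 °C) gives the triethylsilyl enol ether F2 with the C7=C8 double bond. Mukaiyama aldol addition of F2 to acetone (TiCl4, CH2Cl2, −78 °C) then gives 26, where the route is rejoined.

3. Step 21. The photooxygenation of the electron-poor C7=C11 bond may be slow enough for the ene reaction at the angelate double bond and over-oxidation to compete. Fallback: from 31, which carries no angelate, the same photooxygenation gives the hydroperoxide F3. The more acidic hydroperoxy group is silylated selectively (Et3SiCl, imidazole, DMF, −20 °C) to the silyl peroxide F4. The C3 hydroxyl is then esterified through mixed anhydride 33 as in step 19 to give F5, and HF·pyridine removes both silyl groups to arrive at 36.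

**Further compounds**

F1 | step 6 | mirror image of 12, methyl (1S,2S,5S,6R)-3,5-bis(tert-butyldimethylsilyloxy)-6-formyl-1,2-dimethylcyclohex-3-ene-1-carboxylate | C[C@@H]1C(O[Si](C)(C)C(C)(C)C)=C[C@H](O[Si](C)(C)C(C)(C)C)[C@H](C=O)[C@@]1(C)C(=O)OC
F2 | step 15 | triethylsilyl enol ether (C7=C8) of the trans-fused eremophilan-8-one, 1-OTBS, 3-OTES | C[C@H]1[C@@H](O[Si](CC)(CC)CC)C[C@@H](O[Si](C)(C)C(C)(C)C)[C@H]2CC(O[Si](CC)(CC)CC)=CC[C@]12C
F3 | step 21 | 3-hydroxy-11-hydroperoxy-1-(tert-butyldimethylsilyloxy)eremophila-6,9-dien-8-one | C[C@H]1[C@@H](O)C[C@@H](O[Si](C)(C)C(C)(C)C)C2=CC(=O)C(C(C)(C)OO)=C[C@]12C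
F4 | step 21 | 3-hydroxy-11-(triethylsilylperoxy)-1-(tert-butyldimethylsilyloxy)eremophila-6,9-dien-8-one | C[C@H]1[C@@H](O)C[C@@H](O[Si](C)(C)C(C)(C)C)C2=CC(=O)C(C(C)(C)OO[Si](CC)(CC)CC)=C[C@]12C
F5 | step 21 | 3-angeloyloxy-11-(triethylsilylperoxy)-1-(tert-butyldimethylsilyloxy)eremophila-6,9-dien-8-one | C[C@H]1[C@@H](OC(=O)/C(C)=C\C)C[C@@H](O[Si](C)(C)C(C)(C)C)C2=CC(=O)C(C(C)(C)OO[Si](CC)(CC)CC)=C[C@]12C
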